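## Analysis of the target

The target is a tetracyclic depsidone. Ring A is an arene whose carbons are labelled a1 (OMe), a2 (H), a3 (CH3), a4 (carbonyl of the seven-membered lactone), a5 (diaryl ether oxygen) and a6 (CHO). Ring B is an arene labelled b1 (ether oxygen), b2 (ester oxygen), b3 (H), b4 (OH), b5 (lactone carbonyl of the five-membered ring) and b6 (lactol carbon). The two arenes are joined through a 1,4-dioxepinone (ether a5–O–b1, ester a4–C(=O)–O–b2), and ring B is fused to a 3-hydroxyphthalide. The only stereocentre is the lactol carbon on b6, which is (S). It is a hemiacetal and epimerizes through the ring-opened formyl acid, so it cannot be carried through a synthesis and has to be fixed in the last operation. Sensitive groups are the aryl ester of the medium ring (base and nucleophiles), the aldehyde, the lactol and, in any precursor, acetals and an ynol ether (acid). The difficulty is steric: both arenes are pentasubstituted, the ether joins two carbons that each carry two ortho substituents, and the ester carbonyl sits on a4 between a methyl and an aryloxy group. In addition, the three oxygens of ring B must be told apart. The strategy rests on two features. In ring A the oxygens on a1 and a5 are meta with the formyl carbon a6 between them and the ester carbon a4 beside a5, which is the pattern a vinylketene and an ynol ether produce on benzannulation. In ring B the oxygens on b1 and b2 are neighbours and can serve as a two-point tether.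

## Retrosynthetic reasoning

28 from 27. No bond is cut. The (S) lactol 28 is traced to racemic 27, because the hemiacetal carbon equilibrates in solution. The forward step has to move all material into one enantiomer by crystallization under equilibrating conditions.

27 from 26. The protecting C–O bonds are cut and the lactol ring is opened to an ortho ester/acetal pair on b5 and b6. In 26 the formyl group on a6 is a diethyl acetal, b4–O carries a methoxymethyl group, and the hydroxy lactone is stored as methyl ester plus dimethyl acetal. One aqueous acid treatment must remove all of these and let the liberated aldehyde and the ester close to the lactol.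

26 from 25. The a1–O–CH3 bond is cut. Phenol 25 is what the ring-forming step delivers, and it is the only free hydroxyl at that point, so the methylation needs no selectivity.

25 from 21 (key disconnection). Ring A is taken apart at a1–a6, a4–a5 and a1–a2, and a3 is moved back from a4 to a1. This leads to diazo keto ester 21, where a1 is a ketone carbon bearing the isopropenyl group (a2, a3, methyl), a4 is the diazo carbon of an ester on b2–O, and a5≡a6 is an ynol ether on b1–O. The cut is made here because it removes both hindered links at once. The ether oxygen stays on b1 and is attached to an sp carbon, not to a crowded arene. The ester C–O bond is made on a small acyl group. The seven-membered ring is closed through a C–C bond between a4 and a5. The forward step has to generate the vinylketene, add it [2+2] to the tethered ynol ether in the right orientation, and carry the cyclobutenone through ring opening and 6π closure.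

21 from 18 and 19. The a1–a4 bond is cut (aldol retron after adjusting the oxidation level through alcohol 20). This gives aryl diazoacetate 18 and methacrolein 19. The keto ester arm is therefore built at or below room temperature under basic or buffered conditions. Hot or acidic acylketene chemistry would endanger the ynol ether and the phenol beside it.

18 from 15 and 16, and 15 from 14. The ester C–O bond on b2 is cut to phenol 15 and bromoacetyl bromide 16, and the diazo group comes from a sulfonylhydrazine reagent. Phenol 15 is traced to allyl ether 14, since an allyl group does not migrate between catechol oxygens and leaves under neutral palladium catalysis that an ynol ether tolerates.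

14 from 9 and 12. The O–C(sp) bond is cut to phenol 9 and dibromoalkene 12 (copper-catalysed coupling, then elimination). 12 goes back through aldehyde 11 to ester 10. The base-demanding ynol ether synthesis is placed before the base-sensitive aryl ester arm exists.

9 from 7, and 7 back to 4. Phenol 9, with its open ester/acetal pair, is traced to the cyclic pseudo ester 7, in which b5 and b6 are tied into a 3-methoxyphthalide and b1–O is silylated. Freeing that phenoxide is expected to open the ring. The three oxygen substituents of 7 are removed in reverse order of installation (7 to 6 to 5 to 4). In triol 4 the hydroxyls differ in acidity and hydrogen bonding in exactly the order needed: b2 first, b1 second, b4 last.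

4 from 2, and 2 from 1. Triol 4 comes from trimethoxy lactol 2 by ether cleavage. The b6–CHO bond is cut to 2,4,5-trimethoxybenzoic acid 1, whose only position beside the carboxylate is the one to be formylated.

## Alternatives that were turned down

Alternative 1: the ether bond O–a5 is cut on a ring A held at the cyclohexenone level. In the forward step the free b1 hydroxyl of the catechol monoester A1 condenses under acid, with removal of water, with the ring ketone beside the ester carbon and gives the tricyclic aryl enol ether lactone A2.
- For: it uses ordinary condensation chemistry without diazo compounds or light, the ring A carbons come from a cheap diketo ester, and the hindered ether is closed within one molecule. As a single step it is less speculative than the chosen key step.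
- Against: phenols are poor partners for enol etherification of 1,3-diones, and the dione offers a second, less hindered carbonyl. The dehydrating acid is also the condition under which the acetal and ester on ring B of A1 are lost.
- Against: A2 has neither the aromatic oxidation level nor the formyl carbon. Dehydrogenation, formylation at a6 in competition with the more electron-rich b3, methylation and deprotection would follow, at least five steps against three, and the stereocentre of A1 and A2 is carried only to be destroyed.
- Comparison: the risk is moved from the key step into the steps after it. The chosen strategy delivers ring A fully substituted, formyl carbon included, in the ring-forming step.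

Alternative 2: two C–C bonds of ring B are cut (b1–b6 and b4–b5). In the forward step the bis(silyloxy) diene A3, which carries the finished ring A as an aryloxy group at its terminus, adds to the acetal-bearing ynoate A4 in a Diels–Alder reaction and aromatizes by loss of the alkoxy and silyl groups to the diaryl ether A5.
- For: it is convergent, the reaction class is known with predictable orientation, and the crowded ether oxygen is introduced earlier by O-alkylation of a ring A phenol.
- For: A5 has the two ring B phenols already distinguished and the ester/acetal pair in place. On this point it is clearly better than the chosen route, which spends six steps on ring B.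
- Against: the diene terminus bears a di-ortho-substituted aryloxy group and A4 has a single activating group, so the cycloaddition needs temperatures at which such dienes suffer silyl shifts.
- Against: A5 still lacks the seven-membered lactone. That would have to be made from a ring A ester flanked by methyl and aryloxy groups, after telling two methyl esters apart.
- Comparison: its key step closes the easy ring and leaves the hard one. The chosen strategy makes the ester C–O bond on an unhindered acyl group and closes the medium ring through a C–C bond.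

Alternative 3: the bond between a4 and the lactone carbonyl is cut. In the forward step zerovalent palladium inserts into the C–Cl bond of the chloroformate on b2–O of diaryl ether A6, and the aryloxycarbonyl palladium couples with the boronate on a4 to give depsidone A7.
- For: A7 is one acid treatment away from 27, one step fewer after the key step than the chosen route, and the closure is a C–C coupling and not the acylation of a hindered acid.
- Against: the tetra-ortho-substituted diaryl ether of A6 must be made first by substitution at a crowded arene, which is the bond the chosen strategy avoids.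
- Against: the boronate lies between methyl and aryloxy groups (slow transmetalation, protodeboronation). The aryloxycarbonyl palladium species can lose CO, and the base that activates the boronate attacks the chloroformate.
- Against: an intramolecular coupling of a chloroformate of this kind has no precedent either.
- Comparison: the novelty risk is similar, but both arenes must be prepared fully substituted beforehand. The chosen strategy builds ring A from three small pieces.

Key step: step 14

Assumption: the hemiacetal carbon of the hydroxy lactone epimerizes in solution through the ring-opened formyl acid, so the (S) descriptor is taken to describe the crystalline compound; which antipode of the resolving host crystallizes with the (S) lactol cannot be foreseen, and the configuration of the lactol in the first crystals settles the choice.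

## Route

Step 1
Reactants: 1 2,4,5-trimethoxybenzoic acid
Product: 2 3-hydroxy-4,5,7-trimethoxyisobenzofuran-1(3H)-one (racemic lactol, ring form of 2-formyl-3,4,6-trimethoxybenzoic acid)
Conditions: sec-butyllithium (2.2 equiv), TMEDA, THF, −78 °C; DMF; aq. HCl
Reagents that add atoms: N,N-dimethylformamide, CN(C)C=O
Why: Directed ortho metalation of the unprotected benzoic acid: the lithium carboxylate and the 5-methoxy group together direct lithiation to C6, the only position beside the carboxylate; formylation and acid work-up give the formyl acid, which closes to the lactol.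

Step 2
Reactants: 2 3-hydroxy-4,5,7-trimethoxyisobenzofuran-1(3H)-one
Product: 4 4,5,7-trihydroxy-3-methoxyisobenzofuran-1(3H)-one (racemic pseudo ester), via tetrahydroxyphthalide 3 (not isolated)
Conditions: BBr3 (6 equiv), CH2Cl2, −78 → 25 °C; MeOH, 50 °C
Reagents that add atoms: methanol, CO
Why: Lewis acid cleavage of the three aryl methyl ethers, then Fischer-type acetalization of the lactol hydroxyl by the acidic methanol of the quench; the pseudo ester ties aldehyde and acid together while the phenols are differentiated.

Step 3
Reactants: 4 4,5,7-trihydroxy-3-methoxyisobenzofuran-1(3H)-one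
Product: 5 5-(allyloxy)-4,7-dihydroxy-3-methoxyisobenzofuran-1(3H)-one (racemic)
Conditions: allyl bromide (1.05 equiv), KHCO3, DMF, 40 °C, argon
Reagents that add atoms: allyl bromide, C=CCBr
Why: Williamson etherification under weak base should take the most acidic and least hindered hydroxyl: 5-OH (on b2) is para to the lactone carbonyl carbon, 7-OH is hydrogen-bonded to the lactone carbonyl, and 4-OH is the least acidic and flanked on both sides.

Step 4
Reactants: 5 5-(allyloxy)-4,7-dihydroxy-3-methoxyisobenzofuran-1(3H)-one
Product: 6 5-(allyloxy)-4-[(tert-butyldimethylsilyl)oxy]-7-hydroxy-3-methoxyisobenzofuran-1(3H)-one (racemic)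
Conditions: TBSCl (1.1 equiv), imidazole, DMF, 0 °C
Reagents that add atoms: tert-butyldimethylsilyl chloride, CC(C)(C)[Si](C)(C)Cl
Why: Silylation of the one phenol that is not held in a hydrogen bond; the chelated 7-OH should react much more slowly, so the oxygen on b1 that will later carry the ynol ether is marked with a fluoride-labile group.

Step 5
Reactants: 6 5-(allyloxy)-4-[(tert-butyldimethylsilyl)oxy]-7-hydroxy-3-methoxyisobenzofuran-1(3H)-one
Product: 7 5-(allyloxy)-4-[(tert-butyldimethylsilyl)oxy]-3-methoxy-7-(methoxymethoxy)isobenzofuran-1(3H)-one (racemic)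
Conditions: MOMCl (3 equiv), iPr2NEt, CH2Cl2, 0 → 40 °C
Reagents that add atoms: chloromethyl methyl ether, COCCl
Why: O-alkylation of the last, chelated phenol with a chloromethyl ether under amine base; forcing conditions are acceptable because no other nucleophilic site is left.

Step 6
Reactants: 7 5-(allyloxy)-4-[(tert-butyldimethylsilyl)oxy]-3-methoxy-7-(methoxymethoxy)isobenzofuran-1(3H)-one
Product: 9 methyl 4-(allyloxy)-2-(dimethoxymethyl)-3-hydroxy-6-(methoxymethoxy)benzoate, via tetrabutylammonium acetal carboxylate 8 (not isolated)
Conditions: Bu4NF (1.05 equiv), THF–MeOH, 0 → 25 °C; then MeI, 40 °C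
Reagents that add atoms: methanol, CO; iodomethane, CI
Why: Fluoride frees the phenoxide ortho to the acetal carbon, which expels the lactone carboxylate (E1cB, o-quinone methide); methanol adds to the quinone methide carbon, giving the dimethyl acetal with the charge on the more stable carboxylate, and MeI alkylates that carboxylate beside the un-ionized phenol. The reaction type is fluoride-triggered o-quinone methide generation from an o-silyloxybenzyl carboxylate with alcohol capture, then carboxylate O-alkylation; no acid is used, so the product with its free phenol beside an acetal is never exposed to the conditions that would cleave it.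

Step 7
Reactants: 10 ethyl 2,2-diethoxyacetate
Product: 11 2,2-diethoxyacetaldehyde
Conditions: iBu2AlH (1.05 equiv), CH2Cl2, −78 °C; aq. KNaC4H4O6
Reagents that add atoms: none
Why: Partial reduction of an ester; the two α-alkoxy groups stabilize the tetrahedral aluminium hemiacetal at −78 °C, so the aldehyde is released only on work-up.

Step 8
Reactants: 11 2,2-diethoxyacetaldehyde
Product: 12 1,1-dibromo-3,3-diethoxyprop-1-ene
Conditions: CBr4, PPh3, Et3N, CH2Cl2, 0 °C
Reagents that add atoms: tetrabromomethane, BrC(Br)(Br)Br
Why: Ramirez dibromomethylenation of an aldehyde (first stage of the Corey–Fuchs sequence); the amine buffers traces of HBr so that the acetal survives.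

Step 9
Reactants: 9 methyl 4-(allyloxy)-2-(dimethoxymethyl)-3-hydroxy-6-(methoxymethoxy)benzoate; 12 1,1-dibromo-3,3-diethoxyprop-1-ene
Product: 14 methyl 4-(allyloxy)-3-[(3,3-diethoxyprop-1-yn-1-yl)oxy]-2-(dimethoxymethyl)-6-(methoxymethoxy)benzoate, via (Z)-bromo enol ether 13 (not isolated)
Conditions: CuI (10 mol %), 2,2'-bipyridine, K3PO4, toluene, 110 °C; filter; KOtBu, THF, 0 °C
Reagents that add atoms: none
Why: Ullmann-type copper-catalysed coupling of a phenol with a 1,1-dibromoalkene should replace the bromine trans to the acetal-bearing carbon; in the bromo enol ether 13 hydrogen and bromine are anti, so KOtBu eliminates HBr (E2) to the aryl ynol ether. The methyl ester is shielded by two ortho groups, and acetals, allyl and methoxymethyl ethers are inert to these bases.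

Step 10
Reactants: 14 methyl 4-(allyloxy)-3-[(3,3-diethoxyprop-1-yn-1-yl)oxy]-2-(dimethoxymethyl)-6-(methoxymethoxy)benzoate
Product: 15 methyl 3-[(3,3-diethoxyprop-1-yn-1-yl)oxy]-2-(dimethoxymethyl)-4-hydroxy-6-(methoxymethoxy)benzoate
Conditions: Pd(PPh3)4 (5 mol %), morpholine, THF, 0 → 25 °C
Reagents that add atoms: none
Why: Tsuji–Trost deallylation: zerovalent palladium ionizes the aryl allyl ether to a π-allyl complex and the para-ester phenoxide, and morpholine takes up the allyl group; the medium stays basic, which the ynol ether and acetals tolerate. 15 is used at once, because a free phenol beside an ynol ether could add to it on standing or with acid.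

Step 11
Reactants: 15 methyl 3-[(3,3-diethoxyprop-1-yn-1-yl)oxy]-2-(dimethoxymethyl)-4-hydroxy-6-(methoxymethoxy)benzoate; 16 bromoacetyl bromide
Product: 18 methyl 4-[(2-diazoacetyl)oxy]-3-[(3,3-diethoxyprop-1-yn-1-yl)oxy]-2-(dimethoxymethyl)-6-(methoxymethoxy)benzoate, via aryl bromoacetate 17 (not isolated)
Conditions: 2,6-lutidine, CH2Cl2, −40 °C; then TsNHNHTs, DBU, THF, 0 °C
Reagents that add atoms: N,N'-bis(4-methylbenzenesulfonyl)hydrazine, Cc1ccc(cc1)S(=O)(=O)NNS(=O)(=O)c1ccc(C)cc1
Why: O-acylation with the acid bromide caps the phenol at low temperature; the bromoacetate is alkylated by the ditosylhydrazine anion and loses two sulfinates under DBU to give the diazoacetate (bromoacetate-to-diazoacetate conversion with N,N'-ditosylhydrazine). Everything runs at or below 0 °C under base, in place of an acylketene acylation whose heat and acidity the ynol ether would not survive.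

Step 12
Reactants: 18 methyl 4-[(2-diazoacetyl)oxy]-3-[(3,3-diethoxyprop-1-yn-1-yl)oxy]-2-(dimethoxymethyl)-6-(methoxymethoxy)benzoate; 19 methacrolein
Product: 20 methyl 4-[(2-diazo-3-hydroxy-4-methylpent-4-enoyl)oxy]-3-[(3,3-diethoxyprop-1-yn-1-yl)oxy]-2-(dimethoxymethyl)-6-(methoxymethoxy)benzoate (racemic at the carbinol carbon)
Conditions: LiN(SiMe3)2, THF, −78 °C; aq. NH4Cl
Reagents that add atoms: none
Why: Aldol-type addition of the lithiated diazoacetate to the aldehyde carbonyl (1,2-addition of a hard lithium nucleophile to the enal) forms the a1–a4 bond; the new carbinol centre is not controlled and is removed in the next step.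

Step 13
Reactants: 20 methyl 4-[(2-diazo-3-hydroxy-4-methylpent-4-enoyl)oxy]-3-[(3,3-diethoxyprop-1-yn-1-yl)oxy]-2-(dimethoxymethyl)-6-(methoxymethoxy)benzoate
Product: 21 methyl 4-[(2-diazo-4-methyl-3-oxopent-4-enoyl)oxy]-3-[(3,3-diethoxyprop-1-yn-1-yl)oxy]-2-(dimethoxymethyl)-6-(methoxymethoxy)benzoate
Conditions: Dess–Martin periodinane, pyridine, CH2Cl2, 0 → 25 °C
Reagents that add atoms: none
Why: Dess–Martin oxidation of the allylic β-hydroxy-α-diazo ester to the α-diazo-β-keto ester; pyridine buffers the acetic acid released, which protects the ynol ether and the acetals.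

Step 14
Reactants: 21 methyl 4-[(2-diazo-4-methyl-3-oxopent-4-enoyl)oxy]-3-[(3,3-diethoxyprop-1-yn-1-yl)oxy]-2-(dimethoxymethyl)-6-(methoxymethoxy)benzoate
Product: 25 methyl 4-(diethoxymethyl)-6-(dimethoxymethyl)-3-hydroxy-8-(methoxymethoxy)-1-methyl-11-oxo-11H-dibenzo[b,e][1,4]dioxepine-7-carboxylate, via vinylketene 22 (not isolated), via fused cyclobutenone 23 (not isolated), via dienylketene 24 (not isolated)
Conditions: hν (365 nm), degassed toluene (0.003 M), 25 °C; then 80 °C
Reagents that add atoms: none
Why: Proposed new method: light expels N2 from 21 and the isopropenyl group shifts from the ketone carbon to the diazo carbon (Wolff rearrangement), so that vinylketene 22 carries the aryl ester on its α-carbon (a4) and its ketene carbon is the former ketone carbon (a1). The acetal-bearing ynol ether carbon (a6), the nucleophilic one, attacks the ketene carbon and the ester-stabilized enolate carbon then bonds to the aryloxy-bearing alkyne carbon (a5); this second bond of the stepwise [2+2] closes the seven-membered ring (ether O, b1, b2, ester O, carbonyl C, a4, a5) and gives the fused 3-aryloxycyclobutenone 23. At 80 °C 23 opens by 4π electrocyclic cleavage of the bond between its carbonyl and quaternary carbons to dienylketene 24, in which the ring double bond holds the ketene and isopropenyl groups cis, and ring A closes by 6π electrocyclization (a1–a2 bond) and tautomerization to phenol 25. The closest known reaction is the Danheiser benzannulation, in which a vinylketene from photochemical Wolff rearrangement of an unsaturated diazo ketone combines with an alkoxyalkyne to a resorcinol monoether; it has not been run within one molecule or with an ester on the ketene. No stereocentre survives, since the quaternary carbon of 23 becomes sp2. The step needs the [2+2] mode to beat hetero-[4+2] addition through the ester carbonyl (pyranone) and carbocyclic [4+2] addition through the isopropenyl terminus; the ynol ether polarization decides which alkyne carbon meets the ketene carbon, and the two-oxygen tether can bridge only neighbouring atoms of the new ring, which neither the 2,6-bridged pyranone nor the meta-bridged arene allows without severe strain. Light of 365 nm is absorbed by the diazo ketone and not by the aryl ester, and high dilution keeps the ketene from dimerizing or being trapped between molecules.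

Step 15
Reactants: 25 methyl 4-(diethoxymethyl)-6-(dimethoxymethyl)-3-hydroxy-8-(methoxymethoxy)-1-methyl-11-oxo-11H-dibenzo[b,e][1,4]dioxepine-7-carboxylate
Product: 26 methyl 4-(diethoxymethyl)-6-(dimethoxymethyl)-3-methoxy-8-(methoxymethoxy)-1-methyl-11-oxo-11H-dibenzo[b,e][1,4]dioxepine-7-carboxylate
Conditions: MeI, K2CO3, acetone, 25 °C
Reagents that add atoms: iodomethane, CI
Why: Williamson O-methylation of the only free phenol; anhydrous carbonate in acetone offers no nucleophile that could open the aryl ester of the medium ring.

Step 16
Reactants: 26 methyl 4-(diethoxymethyl)-6-(dimethoxymethyl)-3-methoxy-8-(methoxymethoxy)-1-methyl-11-oxo-11H-dibenzo[b,e][1,4]dioxepine-7-carboxylate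
Product: 27 1,4-dihydroxy-10-methoxy-8-methyl-3,7-dioxo-1,3-dihydro-7H-isobenzofuro[4,5-b][1,4]benzodioxepine-11-carbaldehyde (racemic lactol)
Conditions: 2 M HCl, THF, 45 °C
Reagents that add atoms: water, O
Why: Acid hydrolysis removes the methoxymethyl ether and both acetals; the oxocarbenium ion on b6 is captured by the neighbouring ester carbonyl oxygen, and water then expels methanol to give the hydroxy lactone (neighbouring-group-assisted lactol formation). Aryl esters such as the depsidone lactone are stable to aqueous acid at this temperature.

Step 17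
Reactants: 27 racemic lactol
Product: 28 (1S)-1,4-dihydroxy-10-methoxy-8-methyl-3,7-dioxo-1,3-dihydro-7H-isobenzofuro[4,5-b][1,4]benzodioxepine-11-carbaldehyde (the target, (S) at the lactol carbon)
Conditions: TADDOL (1 equiv, enantiomer chosen to crystallize with the (S) lactol), AcOH (cat.), toluene–EtOAc, 50 → 5 °C, slurry; filter; cold Et2O wash
Reagents that add atoms: none
Why: Proposed new method: in solution the hemiacetal carbon of 27 epimerizes through the ring-opened formyl acid (acid-catalysed ring–chain tautomerism), while the enantiopure diol host binds the lactone and hydroxyl groups by hydrogen bonds and should form a less soluble inclusion crystal with one enantiomer, so that crystallization drains that enantiomer and the solution re-equilibrates (crystallization-induced asymmetric transformation, the host chirality setting the (S) centre); cold ether dissolves the host and leaves the sparingly soluble lactol as a solid. The closest known reaction types are the deracemization of epimerizable α-substituted ketones by inclusion crystallization with TADDOL hosts and the epimerizing crystallization of lactol-derived acetals such as 5-alkoxybutenolides.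

## Compound list

1 | 2,4,5-trimethoxybenzoic acid | COc1cc(OC)c(C(=O)O)cc1OC | starting material
2 | 3-hydroxy-4,5,7-trimethoxyisobenzofuran-1(3H)-one (racemic) | COc1cc(OC)c2c(c1OC)C(O)OC2=O | intermediate
3 | 3,4,5,7-tetrahydroxyisobenzofuran-1(3H)-one (racemic) | Oc1cc(O)c2c(c1O)C(O)OC2=O | intermediate (not isolated)
4 | 4,5,7-trihydroxy-3-methoxyisobenzofuran-1(3H)-one (racemic) | COC1OC(=O)c2c(O)cc(O)c(O)c12 | intermediate
5 | 5-(allyloxy)-4,7-dihydroxy-3-methoxyisobenzofuran-1(3H)-one (racemic) | COC1OC(=O)c2c(O)cc(OCC=C)c(O)c12 | intermediate
6 | 5-(allyloxy)-4-[(tert-butyldimethylsilyl)oxy]-7-hydroxy-3-methoxyisobenzofuran-1(3H)-one (racemic) | COC1OC(=O)c2c(O)cc(OCC=C)c(O[Si](C)(C)C(C)(C)C)c12 | intermediate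
7 | 5-(allyloxy)-4-[(tert-butyldimethylsilyl)oxy]-3-methoxy-7-(methoxymethoxy)isobenzofuran-1(3H)-one (racemic) | COCOc1cc(OCC=C)c(O[Si](C)(C)C(C)(C)C)c2c1C(=O)OC2OC | intermediate
8 | tetrabutylammonium 4-(allyloxy)-2-(dimethoxymethyl)-3-hydroxy-6-(methoxymethoxy)benzoate | C=CCOc1cc(OCOC)c(C(=O)[O-])c(C(OC)OC)c1O.CCCC[N+](CCCC)(CCCC)CCCC | intermediate (not isolated)
9 | methyl 4-(allyloxy)-2-(dimethoxymethyl)-3-hydroxy-6-(methoxymethoxy)benzoate | C=CCOc1cc(OCOC)c(C(=O)OC)c(C(OC)OC)c1O | intermediate
10 | ethyl 2,2-diethoxyacetate | CCOC(OCC)C(=O)OCC | starting material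
11 | 2,2-diethoxyacetaldehyde | CCOC(OCC)C=O | intermediate
12 | 1,1-dibromo-3,3-diethoxyprop-1-ene | CCOC(OCC)C=C(Br)Br | intermediate
13 | methyl 4-(allyloxy)-3-{[(1Z)-1-bromo-3,3-diethoxyprop-1-en-1-yl]oxy}-2-(dimethoxymethyl)-6-(methoxymethoxy)benzoate | CCOC(OCC)/C=C(\Br)Oc1c(OCC=C)cc(OCOC)c(C(=O)OC)c1C(OC)OC | intermediate (not isolated)
14 | methyl 4-(allyloxy)-3-[(3,3-diethoxyprop-1-yn-1-yl)oxy]-2-(dimethoxymethyl)-6-(methoxymethoxy)benzoate | CCOC(OCC)C#COc1c(OCC=C)cc(OCOC)c(C(=O)OC)c1C(OC)OC | intermediate
15 | methyl 3-[(3,3-diethoxyprop-1-yn-1-yl)oxy]-2-(dimethoxymethyl)-4-hydroxy-6-(methoxymethoxy)benzoate | CCOC(OCC)C#COc1c(O)cc(OCOC)c(C(=O)OC)c1C(OC)OC | intermediate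
16 | bromoacetyl bromide | BrCC(Br)=O | starting material
17 | methyl 4-[(2-bromoacetyl)oxy]-3-[(3,3-diethoxyprop-1-yn-1-yl)oxy]-2-(dimethoxymethyl)-6-(methoxymethoxy)benzoate | CCOC(OCC)C#COc1c(OC(=O)CBr)cc(OCOC)c(C(=O)OC)c1C(OC)OC | intermediate (not isolated)
18 | methyl 4-[(2-diazoacetyl)oxy]-3-[(3,3-diethoxyprop-1-yn-1-yl)oxy]-2-(dimethoxymethyl)-6-(methoxymethoxy)benzoate | CCOC(OCC)C#COc1c(OC(=O)C=[N+]=[N-])cc(OCOC)c(C(=O)OC)c1C(OC)OC | intermediate
19 | methacrolein (2-methylprop-2-enal) | C=C(C)C=O | starting material
20 | methyl 4-[(2-diazo-3-hydroxy-4-methylpent-4-enoyl)oxy]-3-[(3,3-diethoxyprop-1-yn-1-yl)oxy]-2-(dimethoxymethyl)-6-(methoxymethoxy)benzoate (racemic) | CCOC(OCC)C#COc1c(OC(=O)C(=[N+]=[N-])C(O)C(C)=C)cc(OCOC)c(C(=O)OC)c1C(OC)OC | intermediate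
21 | methyl 4-[(2-diazo-4-methyl-3-oxopent-4-enoyl)oxy]-3-[(3,3-diethoxyprop-1-yn-1-yl)oxy]-2-(dimethoxymethyl)-6-(methoxymethoxy)benzoate | C=C(C)C(=O)C(=[N+]=[N-])C(=O)Oc1cc(OCOC)c(C(=O)OC)c(C(OC)OC)c1OC#CC(OCC)OCC | intermediate
22 | vinylketene: the aryl ester of 3-methyl-2-(oxomethylidene)but-3-enoic acid on b2–O, ynol ether unchanged | C=C(C)C(=C=O)C(=O)Oc1cc(OCOC)c(C(=O)OC)c(C(OC)OC)c1OC#CC(OCC)OCC | intermediate (not isolated)
23 | cyclobutenone fused through its C3–C4 bond to the benzodioxepinone ring; C2 bears the diethoxymethyl group, C3 the ether oxygen, C4 the isopropenyl group and the lactone carbonyl (racemic) | CCOC(OCC)C1=C2Oc3c(C(OC)OC)c(C(=O)OC)c(OCOC)cc3OC(=O)C2(C(C)=C)C1=O | intermediate (not isolated)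
24 | dienylketene: benzodioxepinone whose ring C=C carries the isopropenyl group (on the carbon beside the lactone carbonyl) and a 1-(diethoxymethyl)-2-oxoethenyl group (on the carbon beside the ether oxygen) | CCOC(OCC)C(=C=O)C1=C(C(C)=C)C(=O)Oc2cc(OCOC)c(C(=O)OC)c(C(OC)OC)c2O1 | intermediate (not isolated)
25 | methyl 4-(diethoxymethyl)-6-(dimethoxymethyl)-3-hydroxy-8-(methoxymethoxy)-1-methyl-11-oxo-11H-dibenzo[b,e][1,4]dioxepine-7-carboxylate | Oc1cc(C)c2c(c1C(OCC)OCC)Oc1c(cc(OCOC)c(C(=O)OC)c1C(OC)OC)OC2=O | intermediate
26 | methyl 4-(diethoxymethyl)-6-(dimethoxymethyl)-3-methoxy-8-(methoxymethoxy)-1-methyl-11-oxo-11H-dibenzo[b,e][1,4]dioxepine-7-carboxylate | COc1cc(C)c2c(c1C(OCC)OCC)Oc1c(cc(OCOC)c(C(=O)OC)c1C(OC)OC)OC2=O | intermediate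
27 | 1,4-dihydroxy-10-methoxy-8-methyl-3,7-dioxo-1,3-dihydro-7H-isobenzofuro[4,5-b][1,4]benzodioxepine-11-carbaldehyde (racemic) | COc1cc(C)c2c(c1C=O)Oc1c(cc(O)c3c1C(O)OC3=O)OC2=O | intermediate
28 | (1S)-1,4-dihydroxy-10-methoxy-8-methyl-3,7-dioxo-1,3-dihydro-7H-isobenzofuro[4,5-b][1,4]benzodioxepine-11-carbaldehyde | COc1cc(C)c2c(c1C=O)Oc1c(cc(O)c3c1[C@@H](O)OC3=O)OC2=O | target

## Step count and least certain steps

Total step count: 17. Longest linear sequence: 15 steps (steps 1–6 and 9–17); steps 7 and 8 form the side branch to 12.

Step 14 (key step, proposed new method).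
- What may go wrong: addition of the ester-substituted ketene through its ester carbonyl (hetero-[4+2]) in place of [2+2]; carbene reactions after nitrogen loss without migration; oligomerization of the ketene if the aryl ester cannot reach the s-trans geometry that the seven-membered ring requires; stalling at the cyclobutenone.
- Fallback (nucleophilic aromatic substitution, then lactonization; sets out from 9 and returns at 27):
 - 1-Fluoro-3-methoxy-5-methylbenzene is lithiated between fluorine and methoxy (n-butyllithium, THF, −78 °C) and formylated with DMF to 2-fluoro-6-methoxy-4-methylbenzaldehyde F1.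
 - Bromination para to the methoxy group (NBS, MeCN) gives 3-bromo-2-fluoro-6-methoxy-4-methylbenzaldehyde F2.
 - Alkoxycarbonylation (Pd(OAc)2, 1,1'-bis(diphenylphosphino)ferrocene, CO, Et3N, 2-(trimethylsilyl)ethanol, DMF, 80 °C) gives 2-(trimethylsilyl)ethyl 2-fluoro-3-formyl-4-methoxy-6-methylbenzoate F3.
 - The fluoride of F3, activated by the ortho formyl and ortho ester groups, is displaced by the phenoxide of 9 (Cs2CO3, DMF, 60 °C) to give the diaryl ether 2-(trimethylsilyl)ethyl 2-[6-(allyloxy)-2-(dimethoxymethyl)-3-(methoxycarbonyl)-4-(methoxymethoxy)phenoxy]-3-formyl-4-methoxy-6-methylbenzoate F4.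
 - Bu4NF cleaves the silylethyl ester to 2-[6-(allyloxy)-2-(dimethoxymethyl)-3-(methoxycarbonyl)-4-(methoxymethoxy)phenoxy]-3-formyl-4-methoxy-6-methylbenzoic acid F5.
 - Pd(PPh3)4 with morpholine removes the allyl group to give 2-[2-(dimethoxymethyl)-6-hydroxy-3-(methoxycarbonyl)-4-(methoxymethoxy)phenoxy]-3-formyl-4-methoxy-6-methylbenzoic acid F6.
 - Lactonization with 2-chloro-1-methylpyridinium iodide and Et3N at high dilution closes the seven-membered ring to methyl 6-(dimethoxymethyl)-4-formyl-3-methoxy-8-(methoxymethoxy)-1-methyl-11-oxo-11H-dibenzo[b,e][1,4]dioxepine-7-carboxylate F7.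
 - Aqueous HCl in THF, as in step 16, converts F7 into 27.

Step 17 (proposed new method).
- What may go wrong: no inclusion crystal forms; the crystal is of both enantiomers; the lactol re-equilibrates while the host is washed out.
- Fallback (sets out from 27, returns at 28, makes no new compound): preparative chromatography of 27 on an immobilized amylose tris(3,5-dimethylphenylcarbamate) phase with acid-free, aprotic eluent at low temperature, collecting the (S) fraction into cold anti-solvent so that it crystallizes at once. The (R) fraction is re-equilibrated with a trace of acid and recycled.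

Step 9.
- What may go wrong: slow coupling at a phenol flanked by two ortho groups; loss of methoxide from the ortho acetal of the phenoxide at 110 °C; incomplete elimination.
- Fallback (O-alkylation, then enol triflate elimination; sets out from 9 and returns at 14):
 - 1,1-Diethoxypropan-2-one is brominated at the methyl group to 3-bromo-1,1-diethoxypropan-2-one F8.
 - 9 is alkylated with F8 (K2CO3, acetone) to methyl 4-(allyloxy)-3-(3,3-diethoxy-2-oxopropoxy)-2-(dimethoxymethyl)-6-(methoxymethoxy)benzoate F9.
 - KN(SiMe3)2 and N-phenyl-bis(trifluoromethanesulfonimide) at −78 °C give the enol triflate methyl 4-(allyloxy)-3-({3,3-diethoxy-2-[(trifluoromethanesulfonyl)oxy]prop-1-en-1-yl}oxy)-2-(dimethoxymethyl)-6-(methoxymethoxy)benzoate F10.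
 - KOtBu eliminates triflate from F10 to give 14.

Step 6.
- What may go wrong: incomplete opening of the pseudo ester; re-closure when methanol is removed; competing O-methylation of the phenol.
- Fallback (stepwise, classical; sets out from 6 and returns at 9, bypassing steps 5 and 6):
 - Aqueous trifluoroacetic acid in THF hydrolyses the pseudo ester of 6 to the lactol 5-(allyloxy)-4-[(tert-butyldimethylsilyl)oxy]-3,7-dihydroxyisobenzofuran-1(3H)-one F11.
 - KHCO3 and MeI in DMF alkylate the ring-opened carboxylate to methyl 4-(allyloxy)-3-[(tert-butyldimethylsilyl)oxy]-2-formyl-6-hydroxybenzoate F12.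
 - MOMCl with iPr2NEt gives methyl 4-(allyloxy)-3-[(tert-butyldimethylsilyl)oxy]-2-formyl-6-(methoxymethoxy)benzoate F13.
 - Trimethyl orthoformate in methanol with pyridinium p-toluenesulfonate gives methyl 4-(allyloxy)-3-[(tert-butyldimethylsilyl)oxy]-2-(dimethoxymethyl)-6-(methoxymethoxy)benzoate F14.
 - Bu4NF removes the silyl group from F14 to give 9.

Step 1.
- What may go wrong: lithiation between the two methoxy groups (C3) in place of C6; addition of the alkyllithium to the carboxylate.
- Fallback (stronger directing group; sets out from 1 and returns at 2):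
 - 1 is converted (SOCl2, then diethylamine) into N,N-diethyl-2,4,5-trimethoxybenzamide F15.
 - sec-Butyllithium/TMEDA at −78 °C and DMF give N,N-diethyl-2-formyl-3,4,6-trimethoxybenzamide F16.
 - Hot 6 M HCl cleaves the amide of F16 with participation of the neighbouring formyl group and gives 2.

## Further compounds

F1 | step 14 | 2-fluoro-6-methoxy-4-methylbenzaldehyde | COc1cc(C)cc(F)c1C=O
F2 | step 14 | 3-bromo-2-fluoro-6-methoxy-4-methylbenzaldehyde | COc1cc(C)c(Br)c(F)c1C=O
F3 | step 14 | 2-(trimethylsilyl)ethyl 2-fluoro-3-formyl-4-methoxy-6-methylbenzoate | COc1cc(C)c(C(=O)OCC[Si](C)(C)C)c(F)c1C=O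
F4 | step 14 | 2-(trimethylsilyl)ethyl 2-[6-(allyloxy)-2-(dimethoxymethyl)-3-(methoxycarbonyl)-4-(methoxymethoxy)phenoxy]-3-formyl-4-methoxy-6-methylbenzoate | COc1cc(C)c(C(=O)OCC[Si](C)(C)C)c(Oc2c(OCC=C)cc(OCOC)c(C(=O)OC)c2C(OC)OC)c1C=O
F5 | step 14 | 2-[6-(allyloxy)-2-(dimethoxymethyl)-3-(methoxycarbonyl)-4-(methoxymethoxy)phenoxy]-3-formyl-4-methoxy-6-methylbenzoic acid | COc1cc(C)c(C(=O)O)c(Oc2c(OCC=C)cc(OCOC)c(C(=O)OC)c2C(OC)OC)c1C=O
F6 | step 14 | 2-[2-(dimethoxymethyl)-6-hydroxy-3-(methoxycarbonyl)-4-(methoxymethoxy)phenoxy]-3-formyl-4-methoxy-6-methylbenzoic acid | COc1cc(C)c(C(=O)O)c(Oc2c(O)cc(OCOC)c(C(=O)OC)c2C(OC)OC)c1C=O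
F7 | step 14 | methyl 6-(dimethoxymethyl)-4-formyl-3-methoxy-8-(methoxymethoxy)-1-methyl-11-oxo-11H-dibenzo[b,e][1,4]dioxepine-7-carboxylate | COc1cc(C)c2c(c1C=O)Oc1c(cc(OCOC)c(C(=O)OC)c1C(OC)OC)OC2=O
F0 | step 17 | none | none
F8 | step 9 | 3-bromo-1,1-diethoxypropan-2-one | CCOC(OCC)C(=O)CBr
F9 | step 9 | methyl 4-(allyloxy)-3-(3,3-diethoxy-2-oxopropoxy)-2-(dimethoxymethyl)-6-(methoxymethoxy)benzoate | CCOC(OCC)C(=O)COc1c(OCC=C)cc(OCOC)c(C(=O)OC)c1C(OC)OC
F10 | step 9 | methyl 4-(allyloxy)-3-({3,3-diethoxy-2-[(trifluoromethanesulfonyl)oxy]prop-1-en-1-yl}oxy)-2-(dimethoxymethyl)-6-(methoxymethoxy)benzoate (alkene geometry not fixed) | CCOC(OCC)C(OS(=O)(=O)C(F)(F)F)=COc1c(OCC=C)cc(OCOC)c(C(=O)OC)c1C(OC)OC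
F11 | step 6 | 5-(allyloxy)-4-[(tert-butyldimethylsilyl)oxy]-3,7-dihydroxyisobenzofuran-1(3H)-one (racemic) | OC1OC(=O)c2c(O)cc(OCC=C)c(O[Si](C)(C)C(C)(C)C)c12
F12 | step 6 | methyl 4-(allyloxy)-3-[(tert-butyldimethylsilyl)oxy]-2-formyl-6-hydroxybenzoate | COC(=O)c1c(O)cc(OCC=C)c(O[Si](C)(C)C(C)(C)C)c1C=O
F13 | step 6 | methyl 4-(allyloxy)-3-[(tert-butyldimethylsilyl)oxy]-2-formyl-6-(methoxymethoxy)benzoate | COCOc1cc(OCC=C)c(O[Si](C)(C)C(C)(C)C)c(C=O)c1C(=O)OC
F14 | step 6 | methyl 4-(allyloxy)-3-[(tert-butyldimethylsilyl)oxy]-2-(dimethoxymethyl)-6-(methoxymethoxy)benzoate | COCOc1cc(OCC=C)c(O[Si](C)(C)C(C)(C)C)c(C(OC)OC)c1C(=O)OC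
F15 | step 1 | N,N-diethyl-2,4,5-trimethoxybenzamide | CCN(CC)C(=O)c1cc(OC)c(OC)cc1OC
F16 | step 1 | N,N-diethyl-2-formyl-3,4,6-trimethoxybenzamide | CCN(CC)C(=O)c1c(OC)cc(OC)c(OC)c1C=O
A1 | alternative 1 | methyl 2-(dimethoxymethyl)-3,6-dihydroxy-4-({[(6R)-6-methyl-2,4-dioxocyclohexyl]carbonyl}oxy)benzoate | C[C@@H]1CC(=O)CC(=O)C1C(=O)Oc1cc(O)c(C(=O)OC)c(C(OC)OC)c1O
A2 | alternative 1 | methyl (1R)-6-(dimethoxymethyl)-8-hydroxy-1-methyl-3,11-dioxo-1,2,3,4-tetrahydro-11H-dibenzo[b,e][1,4]dioxepine-7-carboxylate | C[C@@H]1CC(=O)CC2=C1C(=O)Oc1cc(O)c(C(=O)OC)c(C(OC)OC)c1O2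
A3 | alternative 2 | methyl 3-(dimethoxymethyl)-4-methoxy-2-{[4-methoxy-2,4-bis(trimethylsilyloxy)buta-1,3-dien-1-yl]oxy}-6-methylbenzoate | COC(=O)c1c(C)cc(OC)c(C(OC)OC)c1OC=C(O[Si](C)(C)C)C=C(OC)O[Si](C)(C)C
A4 | alternative 2 | methyl 4,4-diethoxybut-2-ynoate | CCOC(OCC)C#CC(=O)OC
A5 | alternative 2 | methyl 2-(diethoxymethyl)-3-[2-(dimethoxymethyl)-3-methoxy-6-(methoxycarbonyl)-5-methylphenoxy]-4,6-dihydroxybenzoate | COC(=O)c1c(C)cc(OC)c(C(OC)OC)c1Oc1c(O)cc(O)c(C(=O)OC)c1C(OCC)OCC
A6 | alternative 3 | methyl 4-[(chlorocarbonyl)oxy]-2-(dimethoxymethyl)-3-[2-formyl-3-methoxy-5-methyl-6-(4,4,5,5-tetramethyl-1,3,2-dioxaborolan-2-yl)phenoxy]-6-(methoxymethoxy)benzoate | COc1cc(C)c(B2OC(C)(C)C(C)(C)O2)c(Oc2c(OC(Cl)=O)cc(OCOC)c(C(=O)OC)c2C(OC)OC)c1C=O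
A7 | alternative 3 | methyl 6-(dimethoxymethyl)-4-formyl-3-methoxy-8-(methoxymethoxy)-1-methyl-11-oxo-11H-dibenzo[b,e][1,4]dioxepine-7-carboxylate | COc1cc(C)c2c(c1C=O)Oc1c(cc(OCOC)c(C(=O)OC)c1C(OC)OC)OC2=O
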